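## The problem

Compound 10 is 2,3,4,6-tetrabromo-1H-indole (C8H3Br4N), an indole in which every carbon except C5, C7 and the two ring-fusion atoms carries bromine. The bicyclic skeleton is trivial and there is no stereocentre, so the only thing to control is the position of four C–Br bonds. C2 and C3 belong to the enamine half of the indole and answer to its innate reactivity. C4 and C6, however, are both meta to the ring nitrogen on C7a, whereas an indole or oxindole nitrogen sends electrophiles to C5 and C7. The benzene-ring pattern must therefore be imposed by a second, stronger director that can be erased afterwards. The feature that allows this is that C4 and C6 share one neighbour, C5, whose para position is the ring-fusion carbon C7a: a donor on C5 has exactly two free activated positions, and they are the two that must be brominated. The fragile elements are the free N–H 2-bromoindole unit (acid- and light-sensitive, prone to oligomerise), which argues for keeping the five-membered ring as a lactam until the last two steps, and the enolisable C3 methylene of that lactam, which competes for electrophiles. Once installed, the aryl bromides rule out hydrogenation over palladium and organolithium reagents, so any reduction must come before the first bromination or be chemoselective.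

## Retrosynthesis

**C3–Br.** The last bond cut is C3–Br, leading from 10 back to 2,4,6-tribromo-1H-indole 9 and N-bromosuccinimide 3. C3 is the most nucleophilic carbon of any indole, so this bromine needs no director and is best introduced last, when the most sensitive compound is handled only once. The alternative of placing the C3 bromine earlier would put a labile α-bromo lactam through the later steps. The forward reaction must stop after one substitution, which the three deactivating bromines of 9 should ensure.

**C2–Br.** The C2–Br bond of 9 is traced to the lactam carbonyl of 4,6-dibromoindolin-2-one 7 and phosphoryl tribromide 8. Direct bromination of an indole attacks C3 before C2, and C2 lithiation of an N-protected indole would suffer lithium–bromine exchange at C4 and C6 and cost two protecting-group steps. The carbonyl oxygen marks C2 unambiguously and also keeps the pyrrole ring masked during the earlier electrophilic chemistry. The forward step must activate an electron-poor lactam without destroying the N–H bromoindole it forms.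

**C5–H from C5–NH2.** The C5 hydrogen of 7 is replaced retrosynthetically by an amino group, giving 5-amino-4,6-dibromoindolin-2-one 5. In the forward sense the amine leaves by diazotisation to the diazonium salt 6 and reductive loss of nitrogen. An amino group is preferred over a hydroxyl director because its removal needs no palladium-mediated reduction that would endanger the aryl bromides. The lactam nitrogen alone cannot serve, since it directs to C5 and C7. The forward step must diazotise a hindered, weakly basic amine without nitrosating the C3 methylene.

**C4–Br and C6–Br (key disconnection).** Both benzene-ring C–Br bonds of 5 are cut at once, leading to 5-aminoindolin-2-one 2 and two equivalents of 3, with the 6-bromo compound 4 as the expected halfway point. The same tactic at the indole level would lose the electrophile to C3 and expose an oxidisable aminoindole. At the indoline level the N1 amine would compete as a director. In the oxindole, N1 is an amide, the C5 amine dominates, and its para position is blocked by C7a. The precursor has no halogen at all. The forward reaction must substitute the hindered C4 position as well as C6, and must leave C7 and C3 alone.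

**C5–NH2 from C5–NO2.** Amine 2 is taken back to 5-nitroindolin-2-one 1 by catalytic hydrogenation, a functional-group change with no selectivity issue because no halogen is yet present. Compound 1 is a stable catalogue compound, whereas 2 is an air-sensitive p-aminoanilide best made immediately before use.

## Roads not taken

**Alternative 1:** ring closure at N1–C2 of a gem-dibromovinyl anilide.
- Cut and key step: the N1–C2 bond of an N-sulfonyl 2-bromoindole is cut back to N-[3,5-dibromo-2-(2,2-dibromovinyl)phenyl]-4-methylbenzenesulfonamide A2. Under carbonate base, optionally with catalytic CuI, the sulfonamide nitrogen displaces one vinylic bromine and closes the pyrrole ring to 2,4,6-tribromo-1-tosyl-1H-indole A1. A2 would come from 2-amino-4,6-dibromobenzaldehyde A3 by N-sulfonylation and Ramirez dibromo-olefination.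
- Merits: the ring and the C2 bromine arise in one regiospecific event. A1 is an N-protected, shelf-stable 2-bromoindole, which is better than the free N–H compound 9 of the chosen route.
- Weak points: the 4,6-dibromo pattern must already be present in A3, a 1,2,3,5-tetrasubstituted benzene that is not a routine catalogue item and needs several steps of its own. The regiochemical problem is moved, not solved. Copper catalysis with two aryl bromides in the molecule invites Ullmann-type side reactions. The deactivated N-sulfonyl indole is sluggish in C3 bromination, and the sulfonyl group must be removed from a tetrabromide at the very end.
- Comparison: the chosen plan has the less stable C2-bromide stage. Against this it creates the benzene pattern from an unhalogenated commercial core in one step and needs no protecting group, so it is clearly shorter.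

**Alternative 2:** construction of the benzene ring by an intramolecular pyridazine Diels–Alder reaction.
- Cut and key step: the C3a–C7a and C4–C5 bonds are cut. The silylalkyne tethered to nitrogen in methyl (5-bromopyridazin-3-yl)[4-(trimethylsilyl)but-3-yn-1-yl]carbamate A5 adds across the two carbon termini of the azadiene. Loss of dinitrogen then gives methyl 6-bromo-4-(trimethylsilyl)indoline-1-carboxylate A4.
- Merits: the positions of the C6 bromine and of the C4 silyl group (a latent bromine through ipso-bromodesilylation) are fixed by connectivity and owe nothing to substituent effects. In this respect the route is more secure than any electrophilic substitution.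
- Weak points: A5 needs a multistep synthesis, and the cycloaddition of a modestly electron-poor pyridazine with a hindered silylalkyne requires very high temperature. After A4 the route still needs bromodesilylation, carbamate cleavage, dehydrogenation of the indoline, and bromination at C3 and C2 of a free indole. For a C8 target without stereocentres this is out of proportion.
- Comparison: the chosen plan relies on directing effects and stoichiometry instead of connectivity, but reaches the same C4/C6 pattern in one step and delivers C2 already functionalised.

**Alternative 3:** Hemetsberger indole synthesis.
- Cut and key step: the N1–C7a bond is cut. Thermolysis of methyl (Z)-2-azido-3-(2,4-dibromophenyl)acrylate A7 releases dinitrogen, and the vinyl nitrene inserts into the only free ortho C–H bond, giving methyl 4,6-dibromo-1H-indole-2-carboxylate A6. A7 comes from Knoevenagel condensation of 2,4-dibromobenzaldehyde A8 with methyl azidoacetate A9.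
- Merits: both benzene-ring bromines are bought in a cheap aldehyde, the cyclisation has no regiochemical choice, and the indole is reached in two steps. For the security of the C4/C6 pattern this road is at least as good as the chosen one, and arguably better.
- Weak points: the C2 ester is the wrong group. It must be hydrolysed and removed by high-temperature decarboxylation in the presence of aryl bromides, after which C3 and then C2 must be brominated on a free indole. The C2 bromination is the less dependable of the two. A direct bromodecarboxylation at C2 is not established for such a substrate. The condensation of an ortho-substituted aldehyde with A9 is often inefficient, and azide thermolysis is a scale hazard.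
- Comparison: overall length is similar. The chosen plan offers a C2 position marked by the lactam oxygen, so the C2 bromine comes from a deoxybromination. It also uses no azide and has no step above 80 °C.

Key step: step 2

## Route

Assumption: 1, 3 and 8 are taken as catalogue chemicals. Amine 2 is prepared fresh because stored samples of this p-aminoanilide darken by air oxidation, and the key step depends on an exact count of brominating agent.

Step 1
Reactants: 1 5-nitroindolin-2-one
Product: 2 5-aminoindolin-2-one
Conditions: H2 (1 atm), 10% Pd/C, MeOH–THF, rt
Reagents that add atoms: none
Why: Heterogeneous catalytic hydrogenation of an aromatic nitro group; the lactam is inert and no carbon–halogen bond is yet present, so Pd/C carries no hydrogenolysis risk. The filtered amine solution should be concentrated and used at once.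

Step 2
Reactants: 2 5-aminoindolin-2-one; 3 N-bromosuccinimide
Product: 5 5-amino-4,6-dibromoindolin-2-one, via 5-amino-6-bromoindolin-2-one 4 (not isolated)
Conditions: NBS (2.0 equiv, in portions), DMF, −10 °C → rt, dark
Reagents that add atoms: N-bromosuccinimide, O=C1CCC(=O)N1Br
Why: Electrophilic aromatic substitution of a free aniline by NBS, the closest known reaction type being the ortho,ortho-dibromination of para-acylamino anilines that precedes a reductive deamination. Each C–Br bond forms through a Wheland intermediate whose positive charge is taken up by the C5 nitrogen as an iminium ion; the open C6 position should react first to give 4, and the second equivalent then substitutes C4, the more hindered ortho site next to C3a. No ring is closed and no stereocentre is created. The selectivity needed is C4 and C6 over C7 and C3: the position para to the amino group is the ring-fusion carbon C7a and is blocked, C7 is meta to the amino group and activated only by the weakly donating lactam nitrogen, and C3 can react only through the lactam enol, which is scarce in neutral DMF at low temperature. Each bromine introduced lowers the nucleophilicity of the ring, so with the NBS charge held at two equivalents a third substitution is not expected. Any 4-bromo isomer formed in the first event converges on the same product 5.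

Step 3
Reactants: 5 5-amino-4,6-dibromoindolin-2-one
Product: 7 4,6-dibromoindolin-2-one, via 4,6-dibromo-2-oxoindoline-5-diazonium hydrogensulfate 6 (not isolated)
Conditions: NaNO2 (1.05 equiv), H2SO4, AcOH–H2O, 0 °C; then 50% aq. H3PO2, 0 °C → rt
Reagents that add atoms: none
Why: Diazotisation followed by hypophosphorous acid hydrodediazoniation (radical-chain reductive deamination), the standard way to erase an amino director flanked by two bromines. Sulfuric acid is used instead of hydrochloric acid to avoid halide exchange at the bromines ortho to the diazonium group, and nitrite is held near one equivalent at 0 °C so that N-nitrosation of the amine outruns C-nitrosation of the C3 methylene.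

Step 4
Reactants: 7 4,6-dibromoindolin-2-one; 8 phosphoryl tribromide
Product: 9 2,4,6-tribromo-1H-indole
Conditions: POBr3 (1.5 equiv), imidazole (1.2 equiv), ClCH2CH2Cl, 80 °C
Reagents that add atoms: phosphoryl tribromide, O=P(Br)(Br)Br
Why: Deoxybromination of a lactam, as known for the conversion of oxindoles into 2-bromoindoles: POBr3 turns the carbonyl oxygen into a phosphoryl leaving group (Vilsmeier-type activation), bromide adds at C2, and elimination with tautomerisation gives the aromatic indole. Imidazole buffers the HBr that would degrade the N–H bromoindole, the aryl bromides are spectators, and 9 should be carried on without storage.

Step 5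
Reactants: 9 2,4,6-tribromo-1H-indole; 3 N-bromosuccinimide
Product: 10 2,3,4,6-tetrabromo-1H-indole
Conditions: NBS (1.0 equiv), DMF, 0 °C → rt, dark
Reagents that add atoms: N-bromosuccinimide, O=C1CCC(=O)N1Br
Why: Electrophilic substitution at C3, the enamine carbon and the only strongly nucleophilic position left, as in the known C3 halogenation of 2-haloindoles with NBS. The benzene ring carries two deactivating bromines, so one equivalent of NBS should stop at the tetrabromide despite the peri C4 bromine.

## Compound list

1 | 5-nitroindolin-2-one | O=C1Cc2cc([N+](=O)[O-])ccc2N1 | starting material
2 | 5-aminoindolin-2-one | Nc1ccc2NC(=O)Cc2c1 | intermediate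
3 | N-bromosuccinimide | O=C1CCC(=O)N1Br | starting material
4 | 5-amino-6-bromoindolin-2-one | Nc1c(Br)cc2NC(=O)Cc2c1 | intermediate
5 | 5-amino-4,6-dibromoindolin-2-one | Nc1c(Br)cc2NC(=O)Cc2c1Br | intermediate
6 | 4,6-dibromo-2-oxoindoline-5-diazonium hydrogensulfate | N#[N+]c1c(Br)cc2NC(=O)Cc2c1Br.OS(=O)(=O)[O-] | intermediate
7 | 4,6-dibromoindolin-2-one | O=C1Cc2c(Br)cc(Br)cc2N1 | intermediate
8 | phosphoryl tribromide | O=P(Br)(Br)Br | starting material
9 | 2,4,6-tribromo-1H-indole | Brc1cc(Br)c2cc(Br)[nH]c2c1 | intermediate
10 | 2,3,4,6-tetrabromo-1H-indole | Brc1cc(Br)c2c(Br)c(Br)[nH]c2c1 | target

## Step count and risk

Total step count: 5. Longest linear sequence: 5 steps (1 → 2 → 5 → 7 → 9 → 10).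

**Step 2 (key step).** The most likely failure is loss of site control in the second bromination. C4 is the more hindered ortho position, and if its substitution lags, bromination can spill over to the C3 methylene through the enol, or the electron-rich ring can be oxidised. In that case no NBS count gives clean 5. The fallback gives up stoichiometric control. Starting from 2, an excess of NBS (about 4.2 equiv, AcOH–MeCN) should brominate the ring and C3 completely, giving 5-amino-3,3,4,6-tetrabromoindolin-2-one F1. The two C3 bromines, which are α to the lactam carbonyl and benzylic, are then removed with Zn dust in AcOH at room temperature, conditions that leave aryl bromides untouched. The route is rejoined at 5.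

**Step 3.** The most likely failure is C-nitrosation of the enolisable C3 methylene competing with diazotisation of the hindered, weakly basic amine, so that oxime formation at C3 consumes nitrite and material. The fallback blocks C3 before the amine is touched. Starting from 5, two further equivalents of NBS in AcOH should give 5-amino-3,3,4,6-tetrabromoindolin-2-one F1, which has no C3 hydrogen. Aprotic hydrodediazoniation (t-BuONO, THF as hydrogen donor, 60 °C) then removes the amino group to give 3,3,4,6-tetrabromoindolin-2-one F2. Zn dust in AcOH strips the C3 bromines, and the route is rejoined at 7.

**Step 4.** The most likely failure is acid-promoted oligomerisation of the free N–H 2-bromoindole in the hot, HBr-generating medium, or its hydrolysis back to the lactam on work-up. Incomplete activation of a lactam deactivated by two bromines is also possible. The fallback gives up the carbonyl as a C2 marker. Starting from 7, borane reduction of the lactam (NaBH4/BF3·OEt2, THF) should give 4,6-dibromo-1H-indole F3. Two equivalents of NBS then brominate C3 first, giving 3,4,6-tribromo-1H-indole F4 in the flask, and then C2, as known for the conversion of indoles into 2,3-dibromoindoles. This fallback rejoins the route at the target 10 and bypasses 9.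

## Further compounds

F1 | step 2 | 5-amino-3,3,4,6-tetrabromoindolin-2-one | Nc1c(Br)cc2NC(=O)C(Br)(Br)c2c1Br
F2 | step 3 | 3,3,4,6-tetrabromoindolin-2-one | O=C1Nc2cc(Br)cc(Br)c2C1(Br)Br
F3 | step 4 | 4,6-dibromo-1H-indole | Brc1cc(Br)c2cc[nH]c2c1
F4 | step 4 | 3,4,6-tribromo-1H-indole | Brc1cc(Br)c2c(Br)c[nH]c2c1
A1 | alternative 1 | 2,4,6-tribromo-1-tosyl-1H-indole | Cc1ccc(cc1)S(=O)(=O)n1c(Br)cc2c(Br)cc(Br)cc21
A2 | alternative 1 | N-[3,5-dibromo-2-(2,2-dibromovinyl)phenyl]-4-methylbenzenesulfonamide | Cc1ccc(cc1)S(=O)(=O)Nc1cc(Br)cc(Br)c1C=C(Br)Br
A3 | alternative 1 | 2-amino-4,6-dibromobenzaldehyde | Nc1cc(Br)cc(Br)c1C=O
A4 | alternative 2 | methyl 6-bromo-4-(trimethylsilyl)indoline-1-carboxylate | COC(=O)N1CCc2c1cc(Br)cc2[Si](C)(C)C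
A5 | alternative 2 | methyl (5-bromopyridazin-3-yl)[4-(trimethylsilyl)but-3-yn-1-yl]carbamate | COC(=O)N(CCC#C[Si](C)(C)C)c1cc(Br)cnn1
A6 | alternative 3 | methyl 4,6-dibromo-1H-indole-2-carboxylate | COC(=O)c1cc2c(Br)cc(Br)cc2[nH]1
A7 | alternative 3 | methyl (Z)-2-azido-3-(2,4-dibromophenyl)acrylate | COC(=O)/C(N=[N+]=[N-])=C/c1ccc(Br)cc1Br
A8 | alternative 3 | 2,4-dibromobenzaldehyde | O=Cc1ccc(Br)cc1Br
A9 | alternative 3 | methyl azidoacetate | COC(=O)CN=[N+]=[N-]
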